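(The constants were set for the occasion; the run is a simulation.)

The protic impurity is charged at less than the starting complex, so its balance comes first.

starting complex 0.010 M; incoming ligand 0.0300 M; protic impurity 5.00 mM; time 4.0 min

    starting complex + incoming ligand ⇌ leaving ligand + complex with one exchanged (K1 = 0.47, k1 = 0.80 M⁻¹ s⁻¹)
    complex with one exchanged + incoming ligand ⇌ leaving ligand + complex with two exchanged (K2 = 0.38, k2 = 0.44 M⁻¹ s⁻¹)
    complex with two exchanged + incoming ligand ⇌ leaving ligand + complex with three exchanged (K3 = 0.15, k3 = 0.38 M⁻¹ s⁻¹)
    protic impurity + starting complex → quenched substrate (k4 = 100 M⁻¹ s⁻¹)

- the complex with two exchanged standing at 4.0 min, as a percentage of the starting complex charged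
- the complex with one exchanged standing at 4.0 min, as a percentage of the starting complex charged

- At the start, the impurity uses up starting complex 21 times faster than the forward step with incoming ligand does, so we let each impurity quench one starting complex, the impurity being the limiting reagent of that step.
- That leaves 50.0% of the charge to exchange: the live share, one minus the impurity charged over the starting complex charged.
- The forward half-lives of the exchange steps, each step taken by itself with the other concentrations as charged, are 0.48 min, 0.88 min and 1.0 min; each is shorter than the 4.0 min allowed, so we take the live share as near balance by then.
- At balance, each complex stands to the one before it as that step's equilibrium constant over the swap ratio, leaving ligand over incoming ligand; per starting complex charged, 3.00 of incoming ligand went in.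
- A first guess of one exchange per live complex gives a swap ratio of 0.200, but the constants then return 1.91 exchanges.
- That guess is the weak link, so we reforge it at the midpoint, 1.46 exchanges: the swap ratio becomes 0.320, and the constants return 1.47.
- We commit to 17.3% complex with two exchanged and 14.6% with one exchanged.
- The forecast gives 16.4% complex with two exchanged and 16.2% with one exchanged, judging that “equilibrium is not quite reached”; its complex with one exchanged stands higher than ours.
- The simulation of this flask gives 16.7% complex with two exchanged and 15.2% with one exchanged, and the forecast is right on both within the tolerance.
- This flask reads 50.0% quenched substrate at 4.00 min, the charge less the live share. In the neighbour charged with 0.0020 M of protic impurity, the live share is 80.0%. One exchange each gives a swap ratio of 0.364 and returns 1.35 exchanges. The midpoint then gives a swap ratio of 0.456, so we reckon 21.7% with two exchanged and 26.0% with one. That neighbour holds 20.0% quenched substrate, 21.8% complex with two exchanged and 26.2% with one exchanged.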